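The partner reached the starting material by dissolving out of a solid reagent, and I had these flasks to reckon.

| setting | oak | cedar | birch | elm | ash |
|---|---|---|---|---|---|
| starting material | 25 mM | 50 mM | 100 mM | 200 mM | 400 mM |
| solid reagent | 65.0 mM | 65.0 mM | 65.0 mM | 65.0 mM | 65.0 mM |
| time | 8.0 min | 8.0 min | 8.0 min | 8.0 min | 8.0 min |

    intermediate ⇌ target (K1 = 0.42, k1 = 0.040 s⁻¹)
    intermediate ⇌ isomer of the product (K2 = 250, k2 = 0.012 s⁻¹)
    starting material + partner → intermediate + released group (k3 = 0.42 L mol⁻¹ s⁻¹)
    solid reagent ⇌ partner, rate k4*(cs4 - [partner]) while solid is left; crystals form when [partner] > cs4 (cs4 = 24 mM, k4 = 0.041 s⁻¹)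

- given per volume of solution although it is solid: solid reagent
- at the start none of the solid reagent is in solution
- "hardly changes" means that all values lie within two and a half points (for a concentration: within two and a half percent of the largest)
- run time (oak): 8.0 min

1. [target] at the end for oak, cedar, birch, elm, ash, in this order
2. how the row runs (rises, then falls / falls, then rises / rises all the way / hardly changes / falls all the way)

I laid out the time scales from the quick end. The exchange of intermediate and target relaxed, both directions together, with a half-life of 0.0854 min. Dissolution had a half-life of 0.282 min, slower than that exchange, so on longer times I treated intermediate and target as one pool, with the target's share at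

share = 0.42 / (1 + 0.42) = 29.6%.

Next came the feed. The solid dissolved at 59.0 mM min⁻¹ at full rate, so its 65.0 mM took about 1.10 min.

In oak and cedar the charge stood below the solid, so I kept the partner near saturation. The starting material then decayed pseudo-first-order with a life of 1.65 min, the same in both, and I expected cedar at twice oak. From birch upward the solid was the limiting reagent, so I expected the feed to stop well before the end, leaving the pool to the leak on the next rung.

The top rung was the leak from the pool to the isomer of the product, which ran through the pool's intermediate part:

drain life = (1 + 0.42) / 0.012 s⁻¹ = 1.97 min.

This drain life, the mean time material stays in the pool once the feed has stopped, is the quantity I carried.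

I tried it on ash, where the starting material took up partner faster than the partner dissolved, so I let the solid dissolve at full rate. Integrating a constant feed into a draining pool gave

pool at end of feed = 59.0 mM min⁻¹ × 1.97 min × (1 − exp(−1.10 min / 1.97 min)) = 49.8 mM,

which decayed to 1.51 mM by the end. The isomer's way back added a target residue of 0.109 mM, so ash came to 0.555 mM of target.

The forecast gave 0.61 mM, 1.38 mM, 1.15 mM, 0.66 mM, 0.6 mM, rises, then falls, expecting with much starting material that “the pool drains away, leaving only a small equilibrium residue”.

The simulation gave 0.640 mM, 1.36 mM, 1.12 mM, 0.753 mM, 0.671 mM, rises, then falls, with the turn at 67 mM.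

Cedar stood at 2.12 times oak, and ash ended at 0.671 mM, above my 0.555 mM. In elm, with 0.00287 mM of partner at 4.00 min, the target above its residue at 80.0 min shrank between 4.00 min and 8.00 min to a fraction 0.138 of its value, against 0.132 from the drain life of 1.97 min.

The numbers of this flask are made up; what happens was integrated by code.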